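**Retrosynthetic overview**

1. Feature: ring A is a benzene ring with OMe at C1 and C3 and its only carbon substituent, the 10-phenyldecyl chain, at C5. This pattern maps onto C2–C7 of a linear 3,5,7-triketo ester: the ring oxygens are the C3 and C5 carbonyl oxygens, the chain-bearing ring carbon is C7, and C2 carries an ester that is removed later.
2. Target 11 ⇒ resorcinol 9 (two O–CH3 bonds) ⇒ resorcylate 7 (the ester carbon is lost by hydrolysis and decarboxylation).
3. 7 ⇒ triketo ester 5 by opening ring A at the C2–C7 bond (intramolecular aldol, dehydration, enolization). Ring A is the only ring built; the terminal phenyl ring comes intact from 1.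
4. 5 ⇒ trianion of 3 + methyl ester 2 (C6–C7 bond, Claisen-type acylation); 2 ⇐ acid 1.

Key step: step 3

Assumption: 11-phenylundecanoic acid and methyl 3,5-dioxohexanoate are taken as catalogue chemicals. The polycarbonyl compounds (3, 5, 6, F4, F5, F8) are drawn as keto tautomers although they should exist largely as enols.

**Route**

Step 1
Reactants: 1 11-phenylundecanoic acid
Product: 2 methyl 11-phenylundecanoate
Conditions: MeOH (solvent), H2SO4 (cat.), reflux
Reagents that add atoms: methanol (SMILES CO)
Why: Fischer esterification in a large excess of methanol drives the equilibrium to the ester, and the saturated chain and the phenyl ring are inert to these conditions.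

Step 2
Reactants: 3 methyl 3,5-dioxohexanoate; 2 methyl 11-phenylundecanoate
Product: 5 methyl 3,5,7-trioxo-17-phenylheptadecanoate, via trilithium trianion of methyl 3,5-dioxohexanoate 4 (not isolated)
Conditions: 3 (2 equiv), LiN(iPr)2 (6 equiv), THF, 0 °C; then 2 (1 equiv), 0 °C to rt; cold aq HCl
Reagents that add atoms: none
Why: Claisen-type C-acylation of a 1,3,5-tricarbonyl trianion, in which the terminal C6 carbanion (formed last, least stabilized, most nucleophilic) attacks the ester carbonyl of 2, while the second equivalent of trianion deprotonates the more acidic tetracarbonyl product and shields it from further attack.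

Step 3
Reactants: 5 methyl 3,5,7-trioxo-17-phenylheptadecanoate
Product: 7 methyl 2,4-dihydroxy-6-(10-phenyldecyl)benzoate, via cyclic aldol adduct 6 (not isolated)
Conditions: aq KOH (0.5 M, excess), THF, 0 °C to rt, Ar; then aq HCl
Reagents that add atoms: none
Why: Hydroxide converts 5 into its enolates, and the C2 carbanion, flanked by the ester and the C3 ketone, adds to the C7 ketone in an intramolecular aldol reaction; the cyclic β-hydroxy diketone 6 then loses water by an E1cB pathway and the C3 and C5 carbonyls enolize, so that ring A emerges aromatic. The closest known reaction type is the base-mediated aldol cyclization of 3,5,7-triketo esters to 6-substituted 2,4-dihydroxybenzoates, the laboratory counterpart of 5-alkylresorcinol biosynthesis. Ring A closes between C2 and C7 in a 6-(enolexo)-exo-trig mode when the ester enolate is taken as the nucleophile (equally allowed as 6-(enolendo)-exo-trig through the C3 enolate). No stereocenter has to be controlled, because both sp3 centers of 6 are erased on aromatization. The step needs the C2-to-C7 aldol to outrun Claisen closure of C6 onto the ester carbonyl, O-cyclization to pyranones and aldol attack of C8 on C3: in cold aqueous hydroxide the ketone is a far better acceptor than the ester, C2 is many pK units more acidic than the singly activated C8, and aromatization makes the aldol channel irreversible. The 10-phenyldecyl tail is a spectator, and partial saponification of the ester would do no harm since the acid 8 lies on the way to 9.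

Step 4
Reactants: 7 methyl 2,4-dihydroxy-6-(10-phenyldecyl)benzoate
Product: 9 5-(10-phenyldecyl)benzene-1,3-diol, via 2,4-dihydroxy-6-(10-phenyldecyl)benzoic acid 8 (not isolated)
Conditions: KOH (excess), degassed H2O/EtOH, reflux, N2; then aq HCl to pH 1, 80 °C
Reagents that add atoms: none
Why: Saponification followed by protodecarboxylation of a β-resorcylic acid, in which ipso protonation ortho and para to the two hydroxyls gives a β-keto-acid-like cyclohexadienone that loses CO2 readily, so the carboxyl acts as a traceless group.

Step 5
Reactants: 9 5-(10-phenyldecyl)benzene-1,3-diol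
Product: 11 1,3-dimethoxy-5-(10-phenyldecyl)benzene, via 3-methoxy-5-(10-phenyldecyl)phenol 10 (not isolated)
Conditions: Me2SO4 (3 equiv), K2CO3 (excess), acetone, reflux
Reagents that add atoms: dimethyl sulfate (SMILES COS(=O)(=O)OC)
Why: Williamson-type O-methylation of the two phenoxides by SN2 attack on dimethyl sulfate, where the weak carbonate base in acetone favours O- over C-alkylation and neither the alkyl chain nor the phenyl ring can react.

**Compound list**

1 | 11-phenylundecanoic acid | O=C(O)CCCCCCCCCCc1ccccc1 | starting material
2 | methyl 11-phenylundecanoate | COC(=O)CCCCCCCCCCc1ccccc1 | intermediate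
3 | methyl 3,5-dioxohexanoate | COC(=O)CC(=O)CC(C)=O | starting material
4 | trilithium trianion of methyl 3,5-dioxohexanoate | [Li+].[Li+].[Li+].C=C([O-])C=C([O-])C=C([O-])OC | intermediate (not isolated)
5 | methyl 3,5,7-trioxo-17-phenylheptadecanoate | COC(=O)CC(=O)CC(=O)CC(=O)CCCCCCCCCCc1ccccc1 | intermediate
6 | methyl 2-hydroxy-4,6-dioxo-2-(10-phenyldecyl)cyclohexane-1-carboxylate (cyclic aldol adduct; both stereocenters undefined and lost on aromatization) | COC(=O)C1C(=O)CC(=O)CC1(O)CCCCCCCCCCc1ccccc1 | intermediate (not isolated)
7 | methyl 2,4-dihydroxy-6-(10-phenyldecyl)benzoate | COC(=O)c1c(O)cc(O)cc1CCCCCCCCCCc1ccccc1 | intermediate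
8 | 2,4-dihydroxy-6-(10-phenyldecyl)benzoic acid | O=C(O)c1c(O)cc(O)cc1CCCCCCCCCCc1ccccc1 | intermediate (not isolated)
9 | 5-(10-phenyldecyl)benzene-1,3-diol | Oc1cc(O)cc(CCCCCCCCCCc2ccccc2)c1 | intermediate
10 | 3-methoxy-5-(10-phenyldecyl)phenol | COc1cc(O)cc(CCCCCCCCCCc2ccccc2)c1 | intermediate (not isolated)
11 | 1,3-dimethoxy-5-(10-phenyldecyl)benzene | COc1cc(CCCCCCCCCCc2ccccc2)cc(OC)c1 | target

**Summary**

Total step count: 5. Longest linear sequence: 5 steps (1 → 2 → 5 → 7 → 9 → 11); compound 3 enters at step 2.

**Steps most likely to fail**

Step 3 (key step). The cyclization may take the Claisen course (C6 onto the ester carbonyl, giving an acylphloroglucinol) or close through oxygen to a pyranone. The triketo ester may also suffer retro-Claisen cleavage in hydroxide before it cyclizes. The fallback sets out from 2 and comes back at 7, building ring A by a Michael–Dieckmann sequence in which no such mode competition exists. Ester 2 is reduced with iBu2AlH in CH2Cl2 at −78 °C to 11-phenylundecanal F1. Wittig olefination of F1 with the stabilized ylide Ph3P=CHC(O)CH3 in toluene should give (E)-14-phenyltetradec-3-en-2-one F2. Treatment of F2 with dimethyl malonate and NaOMe in refluxing MeOH gives the Michael adduct dimethyl 2-(2-oxo-14-phenyltetradecan-4-yl)propanedioate F3. F3 closes in the same flask by Dieckmann condensation of the methyl ketone carbon onto a malonate ester to methyl 2,4-dioxo-6-(10-phenyldecyl)cyclohexane-1-carboxylate F4. Bromination of F4 between the two carbonyls with Br2 in DMF at 0 °C gives methyl 3-bromo-2,4-dioxo-6-(10-phenyldecyl)cyclohexane-1-carboxylate F5. On warming to about 80 °C, F5 should lose HBr and tautomerize to the resorcylate 7.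

Step 2. The strongly basic trianion may remove an α-proton from ester 2 instead of acylating, acylation may occur on oxygen, and the sensitive triketo ester may degrade during the acidic work-up. The fallback sets out from 1 and comes back at 5, releasing the triketo ester under neutral conditions from a masked acylketene. Acid 1 is converted with oxalyl chloride and catalytic DMF in CH2Cl2 into 11-phenylundecanoyl chloride F6. Separately, 2,2,6-trimethyl-4H-1,3-dioxin-4-one is deprotonated with LiN(SiMe3)2 in THF at −78 °C and acetylated with acetyl chloride to 2,2-dimethyl-6-(2-oxopropyl)-4H-1,3-dioxin-4-one F7. The dianion of F7 (LiN(iPr)2 in excess, THF, −78 °C) is acylated at its terminal carbon by F6 to give 6-(2,4-dioxo-14-phenyltetradecyl)-2,2-dimethyl-4H-1,3-dioxin-4-one F8. Heating F8 in toluene at 110 °C with MeOH should expel acetone by a retro-[4+2] reaction, and the acylketene 17-phenylheptadec-1-ene-1,3,5,7-tetrone F9 is trapped by MeOH as triketo ester 5.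

Step 4. Protodecarboxylation may stop short, and the electron-rich resorcinol may be oxidized by air in hot alkali. The fallback sets out from 7 and comes back at 11, methylating before the carboxyl is removed so that the free resorcinol 9 is never handled. Ester 7 is O-methylated twice with Me2SO4 and K2CO3 in refluxing acetone to methyl 2,4-dimethoxy-6-(10-phenyldecyl)benzoate F10. The hindered ester F10 is saponified with KOH in aqueous DMSO at 100 °C to 2,4-dimethoxy-6-(10-phenyldecyl)benzoic acid F11. Protodecarboxylation of this ortho-disubstituted, electron-rich acid with Ag2CO3 (cat.) and AcOH in DMSO at 120 °C should give target 11.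

**Further compounds**

F1 | step 3 | 11-phenylundecanal | O=CCCCCCCCCCCc1ccccc1
F2 | step 3 | (E)-14-phenyltetradec-3-en-2-one | CC(=O)/C=C/CCCCCCCCCCc1ccccc1
F3 | step 3 | dimethyl 2-(2-oxo-14-phenyltetradecan-4-yl)propanedioate (racemic) | COC(=O)C(C(=O)OC)C(CC(C)=O)CCCCCCCCCCc1ccccc1
F4 | step 3 | methyl 2,4-dioxo-6-(10-phenyldecyl)cyclohexane-1-carboxylate (racemic, stereocenters lost later) | COC(=O)C1C(=O)CC(=O)CC1CCCCCCCCCCc1ccccc1
F5 | step 3 | methyl 3-bromo-2,4-dioxo-6-(10-phenyldecyl)cyclohexane-1-carboxylate (stereocenters undefined, lost later) | COC(=O)C1C(=O)C(Br)C(=O)CC1CCCCCCCCCCc1ccccc1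
F6 | step 2 | 11-phenylundecanoyl chloride | O=C(Cl)CCCCCCCCCCc1ccccc1
F7 | step 2 | 2,2-dimethyl-6-(2-oxopropyl)-4H-1,3-dioxin-4-one | CC(=O)CC1=CC(=O)OC(C)(C)O1
F8 | step 2 | 6-(2,4-dioxo-14-phenyltetradecyl)-2,2-dimethyl-4H-1,3-dioxin-4-one | CC1(C)OC(=O)C=C(CC(=O)CC(=O)CCCCCCCCCCc2ccccc2)O1
F9 | step 2 | 17-phenylheptadec-1-ene-1,3,5,7-tetrone (acylketene) | O=C=CC(=O)CC(=O)CC(=O)CCCCCCCCCCc1ccccc1
F10 | step 4 | methyl 2,4-dimethoxy-6-(10-phenyldecyl)benzoate | COC(=O)c1c(OC)cc(OC)cc1CCCCCCCCCCc1ccccc1
F11 | step 4 | 2,4-dimethoxy-6-(10-phenyldecyl)benzoic acid | O=C(O)c1c(OC)cc(OC)cc1CCCCCCCCCCc1ccccc1
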